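**Retrosynthetic overview**

1. The target is released last from its 5,7,4'-tris(MOM) ether by mild acidic acetal cleavage.
2. Ring C is the only ring built: O1–C8a, C4–C4a and O1–C2 are formed in one flask when a ring-A aryne inserts into the carboxyl C–O bond of an (E)-α-aryl-β-methoxyacrylic acid (ring B plus C2, C3, C4), followed by addition–elimination.
3. Feature: in ring A, O1 (on C8a) and the C4 carbonyl (on C4a) sit on neighbouring carbons beside the C5 oxygen. Cutting both bonds leaves an aryne whose parent phenol, 3,5-bis(MOMO)-4-prenylphenol, has a mirror plane through C1 and C4, so a 6- versus 8-prenyl question cannot arise.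
4. Aryne precursor: phloroglucinol → bis-MOM phenol → TIPS ether → lithiation/prenylation between the MOM ethers → phenol → carbamate-directed ortho-silylation → triflate.
5. Acid: 4-chloro-3-methoxyphenol → MOM ether → lithiation/prenylation between OMe and OMOM → aryl boronate → Suzuki coupling with methyl (Z)-2-iodo-3-methoxyacrylate → saponification. Rings A and B are bought as benzene rings.

Key step: step 14

Assumption: prenyl = 3-methylbut-2-en-1-yl and MOM = methoxymethyl throughout; 4-chloro-3-methoxyphenol and methyl (E)-3-methoxyacrylate are taken as catalogue compounds, and the HF released from the acid in step 14 is taken to stay bound to excess CsF without harming the MOM ethers.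

**Route**

Step 1
Reactants: 1 phloroglucinol
Product: 2 3,5-bis(methoxymethoxy)phenol
Conditions: MOMCl (2 equiv), DIPEA, CH2Cl2/DMF, 0 °C → rt; chromatography
Reagents that add atoms: chloromethyl methyl ether, COCCl
Why: Williamson-type O-alkylation of the threefold-symmetric triol with two equivalents of MOMCl should give a statistical mixture from which the single possible bis-ether is separated.

Step 2
Reactants: 2 3,5-bis(methoxymethoxy)phenol
Product: 3 triisopropyl[3,5-bis(methoxymethoxy)phenoxy]silane
Conditions: TIPSCl, imidazole, DMF, rt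
Reagents that add atoms: chlorotriisopropylsilane, CC(C)[Si](Cl)(C(C)C)C(C)C
Why: Imidazole-promoted O-silylation masks O1 with a bulky group that neither directs lithiation nor is attacked by n-BuLi.

Step 3
Reactants: 3 triisopropyl[3,5-bis(methoxymethoxy)phenoxy]silane; 4 prenyl bromide
Product: 6 triisopropyl[3,5-bis(methoxymethoxy)-4-prenylphenoxy]silane, via C4 aryllithium 5 (not isolated)
Conditions: n-BuLi, THF, 0 °C; CuBr·SMe2 (10 mol%), prenyl bromide, −78 °C → rt
Reagents that add atoms: none
Why: Directed ortho-metalation occurs at the one C–H flanked by two chelating MOM ethers (the silyl ether shields its own ortho positions), and copper-catalysed SN2 allylation at the primary carbon of prenyl bromide installs the side chain.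

Step 4
Reactants: 6 triisopropyl[3,5-bis(methoxymethoxy)-4-prenylphenoxy]silane
Product: 7 3,5-bis(methoxymethoxy)-4-prenylphenol
Conditions: Bu4NF, THF, 0 °C; AcOH quench
Reagents that add atoms: none
Why: Fluoride-induced desilylation cleaves only the Si–O bond and should give the mirror-symmetric phenol with acetals and alkene untouched.

Step 5
Reactants: 7 3,5-bis(methoxymethoxy)-4-prenylphenol
Product: 8 3,5-bis(methoxymethoxy)-4-prenylphenyl N-isopropylcarbamate
Conditions: i-PrNCO, Et3N (cat.), CH2Cl2, rt
Reagents that add atoms: isopropyl isocyanate, CC(C)N=C=O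
Why: Base-catalysed addition of the phenol to the isocyanate (carbamoylation) installs a strong ortho-directing group that can later be removed under mild base.

Step 6
Reactants: 8 3,5-bis(methoxymethoxy)-4-prenylphenyl N-isopropylcarbamate
Product: 12 3,5-bis(methoxymethoxy)-4-prenyl-2-(trimethylsilyl)phenyl N-isopropylcarbamate, via N-silyl carbamate 9 (not isolated), via ortho-lithiated N-silyl carbamate 10 (not isolated), via N-silyl C-silyl carbamate 11 (not isolated)
Conditions: TBSOTf, TMEDA, Et2O, 0 °C → rt; n-BuLi, TMEDA, −78 °C; TMSCl, −78 °C → rt; cold aq. NaHSO4 wash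
Reagents that add atoms: chlorotrimethylsilane, C[Si](C)(C)Cl
Why: After N-silylation has masked the N–H, carbamate-directed ortho-metalation at −78 °C takes the ring C–H flanked by carbamate and MOM ether (both ortho sites are equivalent by symmetry), TMSCl traps the aryllithium, and the N–Si bond is hydrolysed on work-up.

Step 7
Reactants: 12 3,5-bis(methoxymethoxy)-4-prenyl-2-(trimethylsilyl)phenyl N-isopropylcarbamate
Product: 14 3,5-bis(methoxymethoxy)-4-prenyl-2-(trimethylsilyl)phenyl trifluoromethanesulfonate, via 2-silylphenol 13 (not isolated)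
Conditions: DBU, Et2NH, MeCN, 40 °C; then PhNTf2, rt
Reagents that add atoms: N-phenylbis(trifluoromethanesulfonimide), O=S(=O)(N(c1ccccc1)S(=O)(=O)C(F)(F)F)C(F)(F)F
Why: E1cB cleavage of the N-monoalkyl carbamate releases the phenoxide (the isocyanate is scavenged by Et2NH as a urea), which is sulfonylated in the same flask by the mild triflyl donor.

Step 8
Reactants: 15 methyl (E)-3-methoxyacrylate
Product: 17 methyl (Z)-2-iodo-3-methoxyacrylate, via iodo acetate adduct 16 (not isolated)
Conditions: NIS, AcOH, CH2Cl2, rt; then Et3N, rt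
Reagents that add atoms: N-iodosuccinimide, O=C1CCC(=O)N1I
Why: Iodo-acetoxylation of the enol ether (iodine to C2, acetate to the oxocarbenium carbon C3) followed by amine-induced elimination of acetic acid should give the α-iodo-β-methoxyacrylate as its Z isomer.

Step 9
Reactants: 18 4-chloro-3-methoxyphenol
Product: 19 1-chloro-2-methoxy-4-(methoxymethoxy)benzene
Conditions: MOMCl, DIPEA, CH2Cl2, 0 °C → rt
Reagents that add atoms: chloromethyl methyl ether, COCCl
Why: Williamson-type O-alkylation protects the only phenol as the acetal that survives fluoride, base and palladium later on.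

Step 10
Reactants: 19 1-chloro-2-methoxy-4-(methoxymethoxy)benzene; 4 prenyl bromide
Product: 21 1-chloro-2-methoxy-4-(methoxymethoxy)-3-prenylbenzene, via C3 aryllithium 20 (not isolated)
Conditions: n-BuLi, TMEDA, THF, −78 → −40 °C; CuBr·SMe2 (10 mol%), prenyl bromide, −78 °C → rt
Reagents that add atoms: none
Why: Directed ortho-metalation takes the C–H flanked cooperatively by OMe and OMOM while the aryl chloride does not exchange with n-BuLi at low temperature, and copper-catalysed SN2 allylation then places the prenyl group at the future C3'.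

Step 11
Reactants: 21 1-chloro-2-methoxy-4-(methoxymethoxy)-3-prenylbenzene
Product: 22 2-[2-methoxy-4-(methoxymethoxy)-3-prenylphenyl]-4,4,5,5-tetramethyl-1,3,2-dioxaborolane
Conditions: B2pin2, Pd2(dba)3 (2 mol%), XPhos, KOAc, dioxane, 100 °C
Reagents that add atoms: bis(pinacolato)diboron, CC1(C)OB(OC1(C)C)B1OC(C)(C)C(C)(C)O1
Why: Miyaura borylation with a bulky electron-rich biarylphosphine on zerovalent palladium allows oxidative addition into the electron-rich aryl chloride, and the trisubstituted alkene and acetal are inert.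

Step 12
Reactants: 22 2-[2-methoxy-4-(methoxymethoxy)-3-prenylphenyl]-4,4,5,5-tetramethyl-1,3,2-dioxaborolane; 17 methyl (Z)-2-iodo-3-methoxyacrylate
Product: 23 methyl (E)-3-methoxy-2-[2-methoxy-4-(methoxymethoxy)-3-prenylphenyl]acrylate
Conditions: Pd(PPh3)4 (5 mol%), K3PO4, dioxane/H2O, 85 °C
Reagents that add atoms: none
Why: Suzuki–Miyaura coupling of the vinyl iodide proceeds with retention of alkene geometry, so the aryl group takes the place of iodine cis to OMe and the descriptor changes from Z to E only by priority rules.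

Step 13
Reactants: 23 methyl (E)-3-methoxy-2-[2-methoxy-4-(methoxymethoxy)-3-prenylphenyl]acrylate
Product: 24 (E)-3-methoxy-2-[2-methoxy-4-(methoxymethoxy)-3-prenylphenyl]acrylic acid
Conditions: LiOH·H2O, THF/MeOH/H2O, 40 °C; then 0.5 M HCl to pH 4–5, 0 °C
Reagents that add atoms: lithium hydroxide monohydrate, [Li+].[OH-].O
Why: Saponification of the methyl ester with mild hydroxide followed by controlled cold acidification should give the free acid with the enol ether and MOM acetal intact.

Step 14
Reactants: 14 3,5-bis(methoxymethoxy)-4-prenyl-2-(trimethylsilyl)phenyl trifluoromethanesulfonate; 24 (E)-3-methoxy-2-[2-methoxy-4-(methoxymethoxy)-3-prenylphenyl]acrylic acid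
Product: 27 5,7-bis(methoxymethoxy)-3-[2-methoxy-4-(methoxymethoxy)-3-prenylphenyl]-6-prenyl-4H-chromen-4-one, via aryne 25 (not isolated), via ortho-hydroxyaryl ketone 26 (not isolated)
Conditions: 14 (1.5 equiv), CsF (5 equiv), THF, 125 °C, sealed tube
Reagents that add atoms: none
Why: Proposed new method: fluoride attacks silicon of 14 and triflate leaves to give aryne 25; the caesium carboxylate of 24 adds to the aryne carbon remote from the C5 MOM ether (future C8a), the aryl anion formed at the future C4a attacks its own ester carbonyl through a four-membered transition state, and the resulting alkoxide opens to the ortho-acyl phenoxide 26. The closest known reaction type is the fluoride-mediated insertion of arynes into the C–O bond of carboxylic acids, which gives ortho-hydroxyaryl ketones and, with unsaturated acids, chromanones or chromones after oxa-Michael closure; new here is an α-aryl-β-methoxyacrylic acid as partner with loss of methoxide as the final event. Ring C closes by 6-endo-trig conjugate addition of the C8a phenoxide to C2 followed by E1cB loss of methoxide, the same addition–elimination at a vinylogous ester that closes deoxybenzoin-derived enol ethers to isoflavones. No stereocentre is formed. The step needs regioselective addition to the unsymmetrical aryne, which the inductive pull of the C5 alkoxy group should secure by making the distal carbon electrophilic and placing the developing charge next to oxygen. It also needs 1,2-attack on the carbonyl to outrun both protonation of the aryl anion and its conjugate attack on the acrylate, which the aprotic medium, the high temperature, the excess CsF and the short reach to the ester carbonyl should favour.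

Step 15
Reactants: 27 5,7-bis(methoxymethoxy)-3-[2-methoxy-4-(methoxymethoxy)-3-prenylphenyl]-6-prenyl-4H-chromen-4-one
Product: 28 2'-methoxylupalbigenin
Conditions: 3 M aq. HCl, MeOH, 40 °C
Reagents that add atoms: none
Why: Acid-catalysed acetal exchange with methanol (MOM ether cleavage) frees the three phenols as dimethoxymethane, and dilute acid at moderate temperature should leave the prenyl double bonds unchanged.

**Compound list**

1 | phloroglucinol | Oc1cc(O)cc(O)c1 | starting material
2 | 3,5-bis(methoxymethoxy)phenol | COCOc1cc(O)cc(OCOC)c1 | intermediate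
3 | triisopropyl[3,5-bis(methoxymethoxy)phenoxy]silane | COCOc1cc(OCOC)cc(O[Si](C(C)C)(C(C)C)C(C)C)c1 | intermediate
4 | prenyl bromide (1-bromo-3-methylbut-2-ene) | CC(C)=CCBr | starting material
5 | [2,6-bis(methoxymethoxy)-4-(triisopropylsilyloxy)phenyl]lithium | [Li]c1c(OCOC)cc(O[Si](C(C)C)(C(C)C)C(C)C)cc1OCOC | intermediate
6 | triisopropyl[3,5-bis(methoxymethoxy)-4-(3-methylbut-2-en-1-yl)phenoxy]silane | COCOc1cc(O[Si](C(C)C)(C(C)C)C(C)C)cc(OCOC)c1CC=C(C)C | intermediate
7 | 3,5-bis(methoxymethoxy)-4-(3-methylbut-2-en-1-yl)phenol | COCOc1cc(O)cc(OCOC)c1CC=C(C)C | intermediate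
8 | 3,5-bis(methoxymethoxy)-4-(3-methylbut-2-en-1-yl)phenyl N-isopropylcarbamate | CC(C)NC(=O)Oc1cc(OCOC)c(CC=C(C)C)c(OCOC)c1 | intermediate
9 | 3,5-bis(methoxymethoxy)-4-(3-methylbut-2-en-1-yl)phenyl N-(tert-butyldimethylsilyl)-N-isopropylcarbamate | CC(C)N(C(=O)Oc1cc(OCOC)c(CC=C(C)C)c(OCOC)c1)[Si](C)(C)C(C)(C)C | intermediate
10 | 2-lithio derivative of 9 | [Li]c1c(OC(=O)N(C(C)C)[Si](C)(C)C(C)(C)C)cc(OCOC)c(CC=C(C)C)c1OCOC | intermediate
11 | 3,5-bis(methoxymethoxy)-4-(3-methylbut-2-en-1-yl)-2-(trimethylsilyl)phenyl N-(tert-butyldimethylsilyl)-N-isopropylcarbamate | C[Si](C)(C)c1c(OC(=O)N(C(C)C)[Si](C)(C)C(C)(C)C)cc(OCOC)c(CC=C(C)C)c1OCOC | intermediate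
12 | 3,5-bis(methoxymethoxy)-4-(3-methylbut-2-en-1-yl)-2-(trimethylsilyl)phenyl N-isopropylcarbamate | C[Si](C)(C)c1c(OC(=O)NC(C)C)cc(OCOC)c(CC=C(C)C)c1OCOC | intermediate
13 | 3,5-bis(methoxymethoxy)-4-(3-methylbut-2-en-1-yl)-2-(trimethylsilyl)phenol | C[Si](C)(C)c1c(O)cc(OCOC)c(CC=C(C)C)c1OCOC | intermediate
14 | 3,5-bis(methoxymethoxy)-4-(3-methylbut-2-en-1-yl)-2-(trimethylsilyl)phenyl trifluoromethanesulfonate | C[Si](C)(C)c1c(OS(=O)(=O)C(F)(F)F)cc(OCOC)c(CC=C(C)C)c1OCOC | intermediate
15 | methyl (E)-3-methoxyprop-2-enoate | CO/C=C/C(=O)OC | starting material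
16 | methyl 3-acetoxy-2-iodo-3-methoxypropanoate (racemic mixture of diastereomers) | COC(OC(C)=O)C(I)C(=O)OC | intermediate
17 | methyl (Z)-2-iodo-3-methoxyprop-2-enoate | CO/C=C(\I)C(=O)OC | intermediate
18 | 4-chloro-3-methoxyphenol | COc1cc(O)ccc1Cl | starting material
19 | 1-chloro-2-methoxy-4-(methoxymethoxy)benzene | COCOc1ccc(Cl)c(OC)c1 | intermediate
20 | [3-chloro-2-methoxy-6-(methoxymethoxy)phenyl]lithium | [Li]c1c(OCOC)ccc(Cl)c1OC | intermediate
21 | 1-chloro-2-methoxy-4-(methoxymethoxy)-3-(3-methylbut-2-en-1-yl)benzene | COCOc1ccc(Cl)c(OC)c1CC=C(C)C | intermediate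
22 | 2-[2-methoxy-4-(methoxymethoxy)-3-(3-methylbut-2-en-1-yl)phenyl]-4,4,5,5-tetramethyl-1,3,2-dioxaborolane | COCOc1ccc(B2OC(C)(C)C(C)(C)O2)c(OC)c1CC=C(C)C | intermediate
23 | methyl (E)-3-methoxy-2-[2-methoxy-4-(methoxymethoxy)-3-(3-methylbut-2-en-1-yl)phenyl]prop-2-enoate | CO/C=C(/C(=O)OC)c1ccc(OCOC)c(CC=C(C)C)c1OC | intermediate
24 | (E)-3-methoxy-2-[2-methoxy-4-(methoxymethoxy)-3-(3-methylbut-2-en-1-yl)phenyl]prop-2-enoic acid | CO/C=C(/C(=O)O)c1ccc(OCOC)c(CC=C(C)C)c1OC | intermediate
25 | 3,5-bis(methoxymethoxy)-4-(3-methylbut-2-en-1-yl)benzyne (triple bond between the former C1 and C2 of 14) | C1#CC(OCOC)=C(CC=C(C)C)C(OCOC)=C1 | intermediate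
26 | (E)-1-[6-hydroxy-2,4-bis(methoxymethoxy)-3-(3-methylbut-2-en-1-yl)phenyl]-3-methoxy-2-[2-methoxy-4-(methoxymethoxy)-3-(3-methylbut-2-en-1-yl)phenyl]prop-2-en-1-one | CO/C=C(/C(=O)c1c(O)cc(OCOC)c(CC=C(C)C)c1OCOC)c1ccc(OCOC)c(CC=C(C)C)c1OC | intermediate
27 | 5,7-bis(methoxymethoxy)-3-[2-methoxy-4-(methoxymethoxy)-3-(3-methylbut-2-en-1-yl)phenyl]-6-(3-methylbut-2-en-1-yl)-4H-chromen-4-one | COc1c(-c2coc3cc(OCOC)c(CC=C(C)C)c(OCOC)c3c2=O)ccc(OCOC)c1CC=C(C)C | intermediate
28 | 2'-methoxylupalbigenin, 5,7-dihydroxy-3-[4-hydroxy-2-methoxy-3-(3-methylbut-2-en-1-yl)phenyl]-6-(3-methylbut-2-en-1-yl)-4H-chromen-4-one | COc1c(-c2coc3cc(O)c(CC=C(C)C)c(O)c3c2=O)ccc(O)c1CC=C(C)C | target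

**Count**

Total steps: 15. Longest linear sequence: 9 steps (steps 1–7, 14, 15, from phloroglucinol). The acid branch is 5 steps (9–13), fed by the one-step iodoacrylate branch (8).

**Steps most likely to fail**

Step 14 (proposed new method). The aryl anion may be protonated before the acyl group migrates, so that the sequence stops at the aryl ester. The anion may instead attack the β-carbon of the acrylate and close toward a coumarin-type ring. Selectivity of addition to the aryne may erode, or the released methoxide may consume aryne. The fallback uses known chemistry only and keeps the symmetric phenol as the source of regiocontrol. It sets out from carbamate 8, which is N-silylated and ortho-lithiated as in step 6 (9, then 10), and the lithium compound is quenched with N-methoxy-N-methylacetamide instead of TMSCl. This gives 2-acetyl-3,5-bis(methoxymethoxy)-4-prenylphenyl N-(tert-butyldimethylsilyl)-N-isopropylcarbamate F1, which the aqueous NaHSO4 wash converts to 2-acetyl-3,5-bis(methoxymethoxy)-4-prenylphenyl N-isopropylcarbamate F2. DBU and Et2NH in MeCN then remove the carbamate to give 1-[6-hydroxy-2,4-bis(methoxymethoxy)-3-prenylphenyl]ethan-1-one F3. Heating with DMF dimethyl acetal should give (E)-3-(dimethylamino)-1-[6-hydroxy-2,4-bis(methoxymethoxy)-3-prenylphenyl]prop-2-en-1-one F4, and iodine in CHCl3 should close it to 3-iodo-5,7-bis(methoxymethoxy)-6-prenyl-4H-chromen-4-one F5. Suzuki–Miyaura coupling of F5 with boronate 22 (PdCl2(dppf), K3PO4, dioxane/H2O) comes back to the route at 27.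

Step 6. Deprotonation at the benzylic and allylic CH2 of the prenyl group, which lies between two coordinating MOM ethers, may compete with ring lithiation, and the carbamoyl group may shift to carbon (anionic ortho-Fries) before the silyl chloride reacts. The fallback replaces directed metalation by a halogen–lithium exchange and retro-Brook sequence. It sets out from phenol 7, whose two ortho positions are equivalent, and NBS in CH2Cl2 at −40 °C should give 2-bromo-3,5-bis(methoxymethoxy)-4-prenylphenol F6. Hexamethyldisilazane in THF then gives [2-bromo-3,5-bis(methoxymethoxy)-4-prenylphenoxy]trimethylsilane F7. Treatment with n-BuLi at −100 → −78 °C effects bromine–lithium exchange and 1,3-migration of silicon from oxygen to carbon. This gives the lithium salt of 13, which is triflated in the same flask with PhNTf2 and comes back to the route at 14.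

Step 15. The liberated phenols at C5, C7 and C4' may add under acid catalysis to the neighbouring prenyl double bonds (chroman formation), or the alkenes may be hydrated, before the last acetal is cleaved. The fallback avoids protic acid. It sets out from 27, and TMSOTf with 2,2'-bipyridyl in MeCN at 0 °C should convert the three aryl MOM ethers into the 5,7,4'-tris(trimethylsilyl) ether of the target F8. Water, or K2CO3 in MeOH, at rt then hydrolyses the silyl ethers and comes back to the route at 28.

**Further compounds**

F1 | step 14 | 2-acetyl-3,5-bis(methoxymethoxy)-4-(3-methylbut-2-en-1-yl)phenyl N-(tert-butyldimethylsilyl)-N-isopropylcarbamate | CC(=O)c1c(OC(=O)N(C(C)C)[Si](C)(C)C(C)(C)C)cc(OCOC)c(CC=C(C)C)c1OCOC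
F2 | step 14 | 2-acetyl-3,5-bis(methoxymethoxy)-4-(3-methylbut-2-en-1-yl)phenyl N-isopropylcarbamate | CC(=O)c1c(OC(=O)NC(C)C)cc(OCOC)c(CC=C(C)C)c1OCOC
F3 | step 14 | 1-[6-hydroxy-2,4-bis(methoxymethoxy)-3-(3-methylbut-2-en-1-yl)phenyl]ethan-1-one | CC(=O)c1c(O)cc(OCOC)c(CC=C(C)C)c1OCOC
F4 | step 14 | (E)-3-(dimethylamino)-1-[6-hydroxy-2,4-bis(methoxymethoxy)-3-(3-methylbut-2-en-1-yl)phenyl]prop-2-en-1-one | CN(C)/C=C/C(=O)c1c(O)cc(OCOC)c(CC=C(C)C)c1OCOC
F5 | step 14 | 3-iodo-5,7-bis(methoxymethoxy)-6-(3-methylbut-2-en-1-yl)-4H-chromen-4-one | COCOc1cc2occ(I)c(=O)c2c(OCOC)c1CC=C(C)C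
F6 | step 6 | 2-bromo-3,5-bis(methoxymethoxy)-4-(3-methylbut-2-en-1-yl)phenol | COCOc1cc(O)c(Br)c(OCOC)c1CC=C(C)C
F7 | step 6 | [2-bromo-3,5-bis(methoxymethoxy)-4-(3-methylbut-2-en-1-yl)phenoxy]trimethylsilane | COCOc1cc(O[Si](C)(C)C)c(Br)c(OCOC)c1CC=C(C)C
F8 | step 15 | 3-[2-methoxy-3-(3-methylbut-2-en-1-yl)-4-(trimethylsilyloxy)phenyl]-6-(3-methylbut-2-en-1-yl)-5,7-bis(trimethylsilyloxy)-4H-chromen-4-one | COc1c(-c2coc3cc(O[Si](C)(C)C)c(CC=C(C)C)c(O[Si](C)(C)C)c3c2=O)ccc(O[Si](C)(C)C)c1CC=C(C)C
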